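**Retrosynthetic overview**
1. The erythro side chain is made last: the carbinol centre by chelation-controlled reduction of an α-aryloxy ketone, the ring A aryl–C(=O) bond by aryllithium addition to an N-methoxy-N-methyl amide, and the ring B O–C bond by Mitsunobu inversion of the (S)-lactic N-methoxy-N-methyl amide.
2. The tetralin carbocycle is closed by forming C1–C8a in a Friedel–Crafts attack of ring C (para to its OMe) on a ring B benzylic cation; the C1–ring B bond comes from an arylmagnesium addition to the N-methoxy-N-methyl amide of a (2S,3R)-2,3-dimethyl-4-arylbutanoic acid.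
3. Feature used: the trans methyls on C2 and C3 sit between C1 (a carboxyl carbon before ring B is attached) and the benzylic C4 methylene on ring C. These four carbons are the C=O, α, β and γ carbons of a γ-aryl butenolide, whose γ C–O bond is hydrogenolysed once it has directed both methylations.
4. Both C–CH3 bonds are made by cuprate addition and enolate methylation on (S)-5-aryl-furan-2(5H)-one, itself made from O-silyl vanillin by asymmetric propiolate addition, cis-semihydrogenation and lactonisation.
5. Ring order: butenolide ring (step 3, temporary, opened in step 5), then the tetralin cyclohexene ring (step 10); rings A, B and C are bought as vanillin and 4-bromo-2-methoxyphenol.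

Key step: step 4

Remark: tetralin locants follow the lignan convention (C1 aryl-bearing, C2 and C3 methyl-bearing, C4 the CH2, OMe on C6, O on C7; ring A = side-chain guaiacyl, ring B = aryl on C1, ring C = fused arene). The facial sense of step 2 (Si-face attack with (S)-1,1'-bi-2-naphthol, as in related BINOL–titanium organozinc additions) is an assumption to be checked by Mosher ester analysis of 5; the antipodal ligand is used if the sense is reversed.

**Route**

Step 1
Reactants: 1 vanillin
Product: 2 3-methoxy-4-(triisopropylsilyloxy)benzaldehyde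
Conditions: TIPSCl, imidazole, DMF, rt
Reagents that add atoms: triisopropylsilyl chloride, CC(C)[Si](Cl)(C(C)C)C(C)C
Why: Silyl ether formation on a phenol; the bulky aryl silyl ether should survive the organometallic, hydrogenation and Lewis acid steps that follow.

Step 2
Reactants: 2 3-methoxy-4-(triisopropylsilyloxy)benzaldehyde; 3 ethyl propiolate
Product: 5 ethyl (R)-4-hydroxy-4-[3-methoxy-4-(triisopropylsilyloxy)phenyl]but-2-ynoate, via alkynylzinc 4 (not isolated)
Conditions: ZnEt2, HMPA, CH2Cl2, rt; then (S)-1,1'-bi-2-naphthol (40 mol%), Ti(OiPr)4; then 2, rt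
Reagents that add atoms: none
Why: Catalytic asymmetric alkynylzinc addition to an aromatic aldehyde, in which the chiral titanium binaphtholate should deliver the propiolate-derived alkynyl group to the Si face of the aldehyde and so set the (R)-carbinol centre.

Step 3
Reactants: 5 ethyl (R)-4-hydroxy-4-[3-methoxy-4-(triisopropylsilyloxy)phenyl]but-2-ynoate
Product: 7 (S)-5-[3-methoxy-4-(triisopropylsilyloxy)phenyl]furan-2(5H)-one, via Z-hydroxy enoate 6 (not isolated)
Conditions: H2 (1 atm), Pd/CaCO3–Pb(OAc)2, quinoline, EtOAc, rt; then pyridinium p-toluenesulfonate (cat.), CH2Cl2, rt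
Reagents that add atoms: none
Why: Lindlar cis-semihydrogenation places hydroxyl and ester on the same side of the alkene so that mild acid-catalysed lactonisation closes the butenolide without base and without touching the carbinol centre (the descriptor changes from R to S only through a CIP priority switch).

Step 4
Reactants: 7 (S)-5-[3-methoxy-4-(triisopropylsilyloxy)phenyl]furan-2(5H)-one
Product: 9 (3S,4S,5S)-5-[3-methoxy-4-(triisopropylsilyloxy)phenyl]-3,4-dimethyldihydrofuran-2(3H)-one, via lithium enolate 8 (not isolated)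
Conditions: Me2CuLi (from MeLi, CuI), Et2O, −78 °C; then MeI (excess), DMPU, THF, −78 to −30 °C
Reagents that add atoms: lithium dimethylcuprate, [Li+].C[Cu-]C; iodomethane, CI
Why: Me2CuLi forms a π-complex with the enoate and adds oxidatively at lactone C4 to give a trivalent copper β-cuprio enolate, and reductive elimination forms the C4–CH3 bond and leaves lithium enolate 8. Enolate 8 is then C-methylated at lactone C3 by MeI in an SN2 step, so both C–CH3 bonds are made in one flask. The closest known reaction type is the tandem cuprate conjugate addition–enolate alkylation (three-component coupling) of 5-substituted furan-2(5H)-ones, which gives trans,trans lactones. No ring is closed; the existing five-membered lactone only acts as a rigid template. The C4 stereocentre is controlled by the C5 aryl group, because the cuprate attacks the face anti to it, and the C3 stereocentre by the new C4 methyl, because MeI approaches the enolate face anti to it. The step needs 1,4- over 1,2-addition (soft cuprate), mono-C-methylation (lithium enolate in THF–DMPU at low temperature) and an intact C5 centre, which the weakly basic cuprate at −78 °C should secure by not deprotonating C5 to the aromatic furanolate.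

Step 5
Reactants: 9 (3S,4S,5S)-5-[3-methoxy-4-(triisopropylsilyloxy)phenyl]-3,4-dimethyldihydrofuran-2(3H)-one
Product: 10 (2S,3R)-4-[3-methoxy-4-(triisopropylsilyloxy)phenyl]-2,3-dimethylbutanoic acid
Conditions: H2 (4 atm), 10% Pd/C, AcOH, 40 °C
Reagents that add atoms: none
Why: Catalytic hydrogenolysis of the benzylic C5–O bond of an electron-rich γ-aryl lactone, which erases the relay stereocentre and leaves the two methyl-bearing centres untouched.

Step 6
Reactants: 10 (2S,3R)-4-[3-methoxy-4-(triisopropylsilyloxy)phenyl]-2,3-dimethylbutanoic acid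
Product: 11 (2S,3R)-N-methoxy-4-[3-methoxy-4-(triisopropylsilyloxy)phenyl]-N,2,3-trimethylbutanamide
Conditions: MeNH(OMe)·HCl, EDCI·HCl, 1-hydroxybenzotriazole, iPr2NEt, CH2Cl2, 0 °C to rt
Reagents that add atoms: N,O-dimethylhydroxylamine hydrochloride, Cl.CNOC
Why: Carbodiimide amide coupling through the hydroxybenzotriazole active ester (Weinreb amide formation), under which an α-alkyl acid without an N-acyl group should not epimerise.

Step 7
Reactants: 12 4-bromo-2-methoxyphenol
Product: 13 1-(benzyloxy)-4-bromo-2-methoxybenzene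
Conditions: BnBr, K2CO3, acetone, reflux
Reagents that add atoms: benzyl bromide, BrCc1ccccc1
Why: Williamson ether synthesis on a phenoxide.

Step 8
Reactants: 13 1-(benzyloxy)-4-bromo-2-methoxybenzene; 11 (2S,3R)-N-methoxy-4-[3-methoxy-4-(triisopropylsilyloxy)phenyl]-N,2,3-trimethylbutanamide
Product: 15 (2S,3R)-1-[4-(benzyloxy)-3-methoxyphenyl]-4-[3-methoxy-4-(triisopropylsilyloxy)phenyl]-2,3-dimethylbutan-1-one, via arylmagnesium bromide 14 (not isolated)
Conditions: Mg, THF, reflux; then 11, THF, 0 °C
Reagents that add atoms: none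
Why: Weinreb ketone synthesis, in which the N-methoxy group holds the adduct until the cold quench so that the Grignard reagent adds once and the α-centre is never exposed to base as a ketone.

Step 9
Reactants: 15 (2S,3R)-1-[4-(benzyloxy)-3-methoxyphenyl]-4-[3-methoxy-4-(triisopropylsilyloxy)phenyl]-2,3-dimethylbutan-1-one
Product: 16 (2S,3R)-1-[4-(benzyloxy)-3-methoxyphenyl]-4-[3-methoxy-4-(triisopropylsilyloxy)phenyl]-2,3-dimethylbutan-1-ol (both C1 epimers)
Conditions: NaBH4, MeOH–THF, 0 °C to rt
Reagents that add atoms: none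
Why: Borohydride reduction of an aryl ketone; the new carbinol configuration does not matter because this carbon becomes a planar cation in the next step.

Step 10
Reactants: 16 (2S,3R)-1-[4-(benzyloxy)-3-methoxyphenyl]-4-[3-methoxy-4-(triisopropylsilyloxy)phenyl]-2,3-dimethylbutan-1-ol (both C1 epimers)
Product: 17 (1S,2S,3R)-1-[4-(benzyloxy)-3-methoxyphenyl]-6-methoxy-2,3-dimethyl-7-(triisopropylsilyloxy)-1,2,3,4-tetrahydronaphthalene
Conditions: BF3·OEt2, CH2Cl2, −78 to 0 °C
Reagents that add atoms: none
Why: Intramolecular Friedel–Crafts alkylation, in which BF3 ionises the p-alkoxybenzylic alcohol and ring C attacks para to its methoxy group through a six-membered chair-like transition state with both methyls and the ring B aryl pseudo-equatorial, which should set C1 trans to the C2 methyl.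

Step 11
Reactants: 17 (1S,2S,3R)-1-[4-(benzyloxy)-3-methoxyphenyl]-6-methoxy-2,3-dimethyl-7-(triisopropylsilyloxy)-1,2,3,4-tetrahydronaphthalene
Product: 18 2-methoxy-4-[(1S,2S,3R)-6-methoxy-2,3-dimethyl-7-(triisopropylsilyloxy)-1,2,3,4-tetrahydronaphthalen-1-yl]phenol
Conditions: H2 (1 atm), 10% Pd/C, EtOAc–EtOH, rt
Reagents that add atoms: none
Why: Hydrogenolysis of a benzyl aryl ether, to which the aryl silyl ether and the doubly benzylic C1–H bond are inert.

Step 12
Reactants: 19 ethyl (S)-lactate
Product: 20 (S)-2-hydroxy-N-methoxy-N-methylpropanamide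
Conditions: MeNH(OMe)·HCl, iPrMgCl, THF, −20 to 0 °C
Reagents that add atoms: N,O-dimethylhydroxylamine hydrochloride, Cl.CNOC
Why: Ester aminolysis by the magnesium amide of N,O-dimethylhydroxylamine (Weinreb amide formation), which does not involve the stereocentre.

Step 13
Reactants: 18 2-methoxy-4-[(1S,2S,3R)-6-methoxy-2,3-dimethyl-7-(triisopropylsilyloxy)-1,2,3,4-tetrahydronaphthalen-1-yl]phenol; 20 (S)-2-hydroxy-N-methoxy-N-methylpropanamide
Product: 21 (R)-N-methoxy-2-{2-methoxy-4-[(1S,2S,3R)-6-methoxy-2,3-dimethyl-7-(triisopropylsilyloxy)-1,2,3,4-tetrahydronaphthalen-1-yl]phenoxy}-N-methylpropanamide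
Conditions: PPh3, DIAD, THF, 0 °C to rt
Reagents that add atoms: none
Why: Mitsunobu etherification, in which the ring B phenoxide displaces the alkoxyphosphonium of the activated α-hydroxy amide by SN2 with inversion, (S) to (R).

Step 14
Reactants: 12 4-bromo-2-methoxyphenol
Product: 22 (4-bromo-2-methoxyphenoxy)triisopropylsilane
Conditions: TIPSCl, imidazole, DMF, rt
Reagents that add atoms: triisopropylsilyl chloride, CC(C)[Si](Cl)(C(C)C)C(C)C
Why: Silyl ether formation on a phenol, chosen so that one fluoride treatment frees both phenols at the end.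

Step 15
Reactants: 22 (4-bromo-2-methoxyphenoxy)triisopropylsilane; 21 (R)-N-methoxy-2-{2-methoxy-4-[(1S,2S,3R)-6-methoxy-2,3-dimethyl-7-(triisopropylsilyloxy)-1,2,3,4-tetrahydronaphthalen-1-yl]phenoxy}-N-methylpropanamide
Product: 24 (R)-1-[3-methoxy-4-(triisopropylsilyloxy)phenyl]-2-{2-methoxy-4-[(1S,2S,3R)-6-methoxy-2,3-dimethyl-7-(triisopropylsilyloxy)-1,2,3,4-tetrahydronaphthalen-1-yl]phenoxy}propan-1-one, via aryllithium 23 (not isolated)
Conditions: n-BuLi, THF, −78 °C; then 21, −78 °C, cold quench
Reagents that add atoms: none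
Why: Bromine–lithium exchange followed by Weinreb ketone synthesis, where addition at −78 °C to the chelating N-methoxy amide should outrun α-deprotonation and so keep the (R)-aryloxy centre.

Step 16
Reactants: 24 (R)-1-[3-methoxy-4-(triisopropylsilyloxy)phenyl]-2-{2-methoxy-4-[(1S,2S,3R)-6-methoxy-2,3-dimethyl-7-(triisopropylsilyloxy)-1,2,3,4-tetrahydronaphthalen-1-yl]phenoxy}propan-1-one
Product: 25 (1S,2R)-1-[3-methoxy-4-(triisopropylsilyloxy)phenyl]-2-{2-methoxy-4-[(1S,2S,3R)-6-methoxy-2,3-dimethyl-7-(triisopropylsilyloxy)-1,2,3,4-tetrahydronaphthalen-1-yl]phenoxy}propan-1-ol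
Conditions: Zn(BH4)2, Et2O, −40 to 0 °C
Reagents that add atoms: none
Why: Chelation-controlled (Cram chelate) hydride reduction, in which zinc bridges the carbonyl oxygen and the α-aryloxy oxygen (assisted by the ortho-methoxy group) and hydride enters from the side of the α-hydrogen, which should give the erythro (1S,2R) alcohol.

Step 17
Reactants: 25 (1S,2R)-1-[3-methoxy-4-(triisopropylsilyloxy)phenyl]-2-{2-methoxy-4-[(1S,2S,3R)-6-methoxy-2,3-dimethyl-7-(triisopropylsilyloxy)-1,2,3,4-tetrahydronaphthalen-1-yl]phenoxy}propan-1-ol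
Product: 26 4-[(1S,2R)-1-hydroxy-2-{4-[(1S,2S,3R)-7-hydroxy-6-methoxy-2,3-dimethyl-1,2,3,4-tetrahydronaphthalen-1-yl]-2-methoxyphenoxy}propyl]-2-methoxyphenol
Conditions: Bu4NF, AcOH, THF, 0 °C to rt
Reagents that add atoms: none
Why: Fluoride cleavage of both aryl silyl ethers, buffered with AcOH so that the freed p-hydroxybenzylic alcohol is not driven towards a quinone methide.

**Compound list**
1 | vanillin | COc1cc(C=O)ccc1O | starting material
2 | 3-methoxy-4-(triisopropylsilyloxy)benzaldehyde | COc1cc(C=O)ccc1O[Si](C(C)C)(C(C)C)C(C)C | intermediate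
3 | ethyl propiolate | CCOC(=O)C#C | starting material
4 | ethyl 3-(ethylzincio)propiolate (alkynylzinc) | CC[Zn]C#CC(=O)OCC | intermediate
5 | ethyl (R)-4-hydroxy-4-[3-methoxy-4-(triisopropylsilyloxy)phenyl]but-2-ynoate | CCOC(=O)C#C[C@H](O)c1ccc(O[Si](C(C)C)(C(C)C)C(C)C)c(OC)c1 | intermediate
6 | ethyl (S,Z)-4-hydroxy-4-[3-methoxy-4-(triisopropylsilyloxy)phenyl]but-2-enoate | CCOC(=O)/C=C\[C@H](O)c1ccc(O[Si](C(C)C)(C(C)C)C(C)C)c(OC)c1 | intermediate
7 | (S)-5-[3-methoxy-4-(triisopropylsilyloxy)phenyl]furan-2(5H)-one | O=C1C=C[C@@H](c2ccc(O[Si](C(C)C)(C(C)C)C(C)C)c(OC)c2)O1 | intermediate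
8 | lithium (4S,5S)-5-[3-methoxy-4-(triisopropylsilyloxy)phenyl]-4-methyl-4,5-dihydrofuran-2-olate | [Li]OC1=C[C@H](C)[C@@H](c2ccc(O[Si](C(C)C)(C(C)C)C(C)C)c(OC)c2)O1 | intermediate
9 | (3S,4S,5S)-5-[3-methoxy-4-(triisopropylsilyloxy)phenyl]-3,4-dimethyldihydrofuran-2(3H)-one | O=C1O[C@H](c2ccc(O[Si](C(C)C)(C(C)C)C(C)C)c(OC)c2)[C@@H](C)[C@@H]1C | intermediate
10 | (2S,3R)-4-[3-methoxy-4-(triisopropylsilyloxy)phenyl]-2,3-dimethylbutanoic acid | OC(=O)[C@@H](C)[C@H](C)Cc1ccc(O[Si](C(C)C)(C(C)C)C(C)C)c(OC)c1 | intermediate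
11 | (2S,3R)-N-methoxy-4-[3-methoxy-4-(triisopropylsilyloxy)phenyl]-N,2,3-trimethylbutanamide | CON(C)C(=O)[C@@H](C)[C@H](C)Cc1ccc(O[Si](C(C)C)(C(C)C)C(C)C)c(OC)c1 | intermediate
12 | 4-bromo-2-methoxyphenol | COc1cc(Br)ccc1O | starting material
13 | 1-(benzyloxy)-4-bromo-2-methoxybenzene | COc1cc(Br)ccc1OCc1ccccc1 | intermediate
14 | [4-(benzyloxy)-3-methoxyphenyl]magnesium bromide | COc1cc([Mg]Br)ccc1OCc1ccccc1 | intermediate
15 | (2S,3R)-1-[4-(benzyloxy)-3-methoxyphenyl]-4-[3-methoxy-4-(triisopropylsilyloxy)phenyl]-2,3-dimethylbutan-1-one | COc1cc(C(=O)[C@@H](C)[C@H](C)Cc2ccc(O[Si](C(C)C)(C(C)C)C(C)C)c(OC)c2)ccc1OCc1ccccc1 | intermediate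
16 | (2S,3R)-1-[4-(benzyloxy)-3-methoxyphenyl]-4-[3-methoxy-4-(triisopropylsilyloxy)phenyl]-2,3-dimethylbutan-1-ol (both C1 epimers) | COc1cc(C(O)[C@@H](C)[C@H](C)Cc2ccc(O[Si](C(C)C)(C(C)C)C(C)C)c(OC)c2)ccc1OCc1ccccc1 | intermediate
17 | (1S,2S,3R)-1-[4-(benzyloxy)-3-methoxyphenyl]-6-methoxy-2,3-dimethyl-7-(triisopropylsilyloxy)-1,2,3,4-tetrahydronaphthalene | COc1cc([C@H]2c3cc(O[Si](C(C)C)(C(C)C)C(C)C)c(OC)cc3C[C@@H](C)[C@@H]2C)ccc1OCc1ccccc1 | intermediate
18 | 2-methoxy-4-[(1S,2S,3R)-6-methoxy-2,3-dimethyl-7-(triisopropylsilyloxy)-1,2,3,4-tetrahydronaphthalen-1-yl]phenol | COc1cc([C@H]2c3cc(O[Si](C(C)C)(C(C)C)C(C)C)c(OC)cc3C[C@@H](C)[C@@H]2C)ccc1O | intermediate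
19 | ethyl (S)-lactate | CCOC(=O)[C@H](C)O | starting material
20 | (S)-2-hydroxy-N-methoxy-N-methylpropanamide | C[C@H](O)C(=O)N(C)OC | intermediate
21 | (R)-N-methoxy-2-{2-methoxy-4-[(1S,2S,3R)-6-methoxy-2,3-dimethyl-7-(triisopropylsilyloxy)-1,2,3,4-tetrahydronaphthalen-1-yl]phenoxy}-N-methylpropanamide | CON(C)C(=O)[C@@H](C)Oc1ccc([C@H]2c3cc(O[Si](C(C)C)(C(C)C)C(C)C)c(OC)cc3C[C@@H](C)[C@@H]2C)cc1OC | intermediate
22 | (4-bromo-2-methoxyphenoxy)triisopropylsilane | COc1cc(Br)ccc1O[Si](C(C)C)(C(C)C)C(C)C | intermediate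
23 | [3-methoxy-4-(triisopropylsilyloxy)phenyl]lithium | [Li]c1ccc(O[Si](C(C)C)(C(C)C)C(C)C)c(OC)c1 | intermediate
24 | (R)-1-[3-methoxy-4-(triisopropylsilyloxy)phenyl]-2-{2-methoxy-4-[(1S,2S,3R)-6-methoxy-2,3-dimethyl-7-(triisopropylsilyloxy)-1,2,3,4-tetrahydronaphthalen-1-yl]phenoxy}propan-1-one | COc1cc(C(=O)[C@@H](C)Oc2ccc([C@H]3c4cc(O[Si](C(C)C)(C(C)C)C(C)C)c(OC)cc4C[C@@H](C)[C@@H]3C)cc2OC)ccc1O[Si](C(C)C)(C(C)C)C(C)C | intermediate
25 | (1S,2R)-1-[3-methoxy-4-(triisopropylsilyloxy)phenyl]-2-{2-methoxy-4-[(1S,2S,3R)-6-methoxy-2,3-dimethyl-7-(triisopropylsilyloxy)-1,2,3,4-tetrahydronaphthalen-1-yl]phenoxy}propan-1-ol | COc1cc([C@H](O)[C@@H](C)Oc2ccc([C@H]3c4cc(O[Si](C(C)C)(C(C)C)C(C)C)c(OC)cc4C[C@@H](C)[C@@H]3C)cc2OC)ccc1O[Si](C(C)C)(C(C)C)C(C)C | intermediate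
26 | 4-[(1S,2R)-1-hydroxy-2-{4-[(1S,2S,3R)-7-hydroxy-6-methoxy-2,3-dimethyl-1,2,3,4-tetrahydronaphthalen-1-yl]-2-methoxyphenoxy}propyl]-2-methoxyphenol (CID53359464) | COc1cc([C@H](O)[C@@H](C)Oc2ccc([C@H]3c4cc(O)c(OC)cc4C[C@@H](C)[C@@H]3C)cc2OC)ccc1O | target

**Step count and risks**

Total step count: 17. Longest linear sequence: 14 steps from vanillin (steps 1–6, 8–11, 13, 15–17); steps 7, 12 and 14 prepare side fragments.

Steps most likely to fail:

Step 4. The copper-containing enolate may be trapped incompletely or unselectively: proton transfer between enolate and product would lead to unmethylated and doubly methylated material and to a mixture of C3 epimers. Any γ-deprotonation of the butenolide would also erode the configuration at C5, and with it the absolute configuration of both methyl centres. The fallback sets out from 7 and separates the two bond formations. The conjugate addition (Me2CuLi, Et2O, −78 °C) is quenched with a proton source to isolate (4S,5S)-5-[3-methoxy-4-(triisopropylsilyloxy)phenyl]-4-methyldihydrofuran-2(3H)-one F1. This lactone is then deprotonated in a separate operation with LiN(iPr)2 in THF at −78 °C to give copper-free enolate 8 and methylated with MeI, anti to the C4 methyl. The fallback comes back to the route at 9.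

Step 2. The electron-rich, silyloxy-substituted aldehyde may react slowly, which would allow competing ethyl transfer from zinc and insufficient facial discrimination, so that 5 (and every later compound) is not enantiopure. The fallback sets out from 2 and sets the benzylic centre by ketone reduction instead. A Stetter reaction of 2 with ethyl acrylate (3-benzyl-5-(2-hydroxyethyl)-4-methylthiazolium chloride, Et3N, EtOH, 80 °C) should give ethyl 4-[3-methoxy-4-(triisopropylsilyloxy)phenyl]-4-oxobutanoate F2. Noyori asymmetric transfer hydrogenation of this aryl ketone (RuCl[(S,S)-TsDPEN](p-cymene), HCO2H–Et3N) should give ethyl (S)-4-hydroxy-4-[3-methoxy-4-(triisopropylsilyloxy)phenyl]butanoate F3, with the predictable sense of aryl alkyl ketones. Acid-catalysed lactonisation then gives (S)-5-[3-methoxy-4-(triisopropylsilyloxy)phenyl]dihydrofuran-2(3H)-one F4. α-Selenenylation (LiN(iPr)2, PhSeBr, THF, −78 °C) gives (5S)-5-[3-methoxy-4-(triisopropylsilyloxy)phenyl]-3-(phenylselanyl)dihydrofuran-2(3H)-one F5. Oxidation with H2O2 gives the selenoxide (5S)-5-[3-methoxy-4-(triisopropylsilyloxy)phenyl]-3-(phenylseleninyl)dihydrofuran-2(3H)-one F6, which undergoes syn-elimination. The fallback comes back to the route at 7, bypassing steps 2 and 3.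

Step 16. Chelation by zinc may be weak because an aryl ether is a poor donor, so that Felkin–Anh attack competes and facial selectivity at the carbonyl is poor; the α-aryloxy ketone may also epimerise before it is reduced. The fallback sets out from 24 and replaces substrate control by catalyst control. A Corey–Bakshi–Shibata reduction with BH3·SMe2 and (S)-1-methyl-3,3-diphenyltetrahydro-1H,3H-pyrrolo[1,2-c][1,3,2]oxazaborole in THF at −20 °C treats the ring A aryl as the large group and should deliver hydride to the face that gives the (1S)-carbinol, under non-basic conditions. The fallback comes back to the route at 25 and passes through no new compound, F0.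

Further compounds
F1 | step 4 | (4S,5S)-5-[3-methoxy-4-(triisopropylsilyloxy)phenyl]-4-methyldihydrofuran-2(3H)-one | O=C1O[C@H](c2ccc(O[Si](C(C)C)(C(C)C)C(C)C)c(OC)c2)[C@@H](C)C1
F2 | step 2 | ethyl 4-[3-methoxy-4-(triisopropylsilyloxy)phenyl]-4-oxobutanoate | CCOC(=O)CCC(=O)c1ccc(O[Si](C(C)C)(C(C)C)C(C)C)c(OC)c1
F3 | step 2 | ethyl (S)-4-hydroxy-4-[3-methoxy-4-(triisopropylsilyloxy)phenyl]butanoate | CCOC(=O)CC[C@H](O)c1ccc(O[Si](C(C)C)(C(C)C)C(C)C)c(OC)c1
F4 | step 2 | (S)-5-[3-methoxy-4-(triisopropylsilyloxy)phenyl]dihydrofuran-2(3H)-one | O=C1CC[C@@H](c2ccc(O[Si](C(C)C)(C(C)C)C(C)C)c(OC)c2)O1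
F5 | step 2 | (5S)-5-[3-methoxy-4-(triisopropylsilyloxy)phenyl]-3-(phenylselanyl)dihydrofuran-2(3H)-one (C3 epimers) | O=C1C([Se]c3ccccc3)C[C@@H](c2ccc(O[Si](C(C)C)(C(C)C)C(C)C)c(OC)c2)O1
F6 | step 2 | (5S)-5-[3-methoxy-4-(triisopropylsilyloxy)phenyl]-3-(phenylseleninyl)dihydrofuran-2(3H)-one | O=C1C([Se](=O)c3ccccc3)C[C@@H](c2ccc(O[Si](C(C)C)(C(C)C)C(C)C)c(OC)c2)O1
F0 | step 16 | none | none
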